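The readings were generated by integration with made-up constants; the scatter is artificial.

The vessel is closed, stirred and isothermal: substrate opens to an intermediate, which first nucleophile turns into target and second nucleophile into other capture product.

| flask | substrate | first nucleophile | second nucleophile | capture agent | remark | time |
|---|---|---|---|---|---|---|
| gamma | 32 mM | 80 mM | 32 mM | 0.43 mM | run made earlier |  |
| alpha | 32 mM | 80 mM | 32 mM | 0.96 mM | run made earlier |  |
| flask | 32 mM | 80.0 mM | 32.0 mM | 0.640 mM |  | 20 min |

| run | time / min | other capture product / % | target / % |
|---|---|---|---|
| gamma | 1.00 | 34.4 | 4.7 |
| gamma | 1.50 | 46.3 | 5.0 |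
| gamma | 2.50 | 60.7 | 5.6 |
| gamma | 4.00 | 71.6 | 7.8 |
| gamma | 8.00 | 79.6 | 9.8 |
| gamma | 12.0 | 81.6 | 8.8 |
| alpha | 2.00 | 53.2 | 6.3 |
| alpha | 4.00 | 71.4 | 7.7 |
| alpha | 6.00 | 77.0 | 8.8 |
| alpha | 8.00 | 79.3 | 9.7 |
| alpha | 10.0 | 80.6 | 9.7 |
| alpha | 12.0 | 80.9 | 9.1 |

(standard deviation of a reading: 0.5 percentage points)

- on the list of suspects stand: first nucleophile + open intermediate -> target; target <-> isomer of the product; substrate <-> open intermediate; second nucleophile + open intermediate -> other capture product; open intermediate + capture agent -> trapped intermediate

- ratio of other capture product to target at 1.5 s
- ratio of other capture product to target at 40 s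
- ratio of other capture product to target at 20 min
- which of other capture product and target there is more of at 20 min

The two runs differ in capture agent, yet their last readings of other capture product differ by 0.7 percentage points, with a scatter of 0.5 points on each, so I took their mean, 81.2%. But target reads 8.95%, leaving a gap of 9.80%. The alpha charge of capture agent, 3.00% of the substrate, is smaller than that gap, so I counted the gap as isomer of the product, which took first nucleophile on its way.

Both nucleophiles draw on one intermediate, which cancels when their rates are divided. Integrated, the fraction of second nucleophile left equals the fraction of first nucleophile left raised to a power s. The readings leave 18.8% and 92.5%, so s is 21.5. This s, the selectivity factor, is the second nucleophile's rate constant over the first's.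

The target readings change over minutes, and 1.5 s is shorter than the first reading of the gamma run, so I took the ratio there as s times the second nucleophile's charge over the first's, 8.59. For 20 min I took the ratio of the mean readings at 12.0 min, 9.07, with other capture product ahead.

The forecast, “Integrating the competition with a mass balance”, gave 10 at 1.5 s, 9.5 at 40 s and 8.8 at 20 min, with other capture product ahead, so its start stood above mine and its end below mine.

The flask gives 8.64 at 1.5 s, 9.31 at 40 s and 8.64 at 20 min, with 81.2% of other capture product against 9.40% of target.

    first nucleophile + open intermediate → target (k = 9.30 /M/s)
    target ⇌ isomer of the product (K = 0.990, k = 0.0130 /s)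
    substrate ⇌ open intermediate (K = 0.0190, k = 0.00900 /s)
    second nucleophile + open intermediate → other capture product (k = 200 /M/s)
    open intermediate + capture agent → trapped intermediate (k = 2.50 /M/s)

This flask's ratio at 1.5 s is 8.64 against my 8.59. In the neighbouring flask, charged with 48 mM of first nucleophile and otherwise as in the recipe, the same s times the second nucleophile's charge over that smaller charge gives 14.3. That neighbour's ratio of other capture product to target at 1.5 s is 14.4.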